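**Plan**

- Retrosynthesis: one strategic cut, the C3'–C8'' biaryl bond, splits the target into (2S)-naringenin and its 7-O-methyl ether (2S)-sakuranetin. The only other cuts are the 7''-O–CH3 bond and one temporary O-acetyl mask.
- Enabling feature: C3' is ortho to the 4'-OH on ring B of the naringenin half. C8'' is para to the 5''-OH and lies between O1'' and the 7''-OMe on ring A of the sakuranetin half. The bond therefore joins the ortho position of one phenol to the para position of another, the mark of an oxidative phenol coupling.
- Forward order: naringenin → sakuranetin (7-O-methylation) → its 4'-O-acetate (so that this half cannot act as the phenoxyl partner) → cytochrome P450 catalysed cross-dehydrogenative coupling with a second molecule of naringenin → removal of the acetate.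
- No ring is built: rings A, B and C of both halves come intact from the chiral pool, and no halogen, boron or tether is installed or removed.
- Stereochemistry: both (S) centres (C2 and C2'') come from commercial (2S)-naringenin. Every step is neutral or acidic so that neither pyranone opens by retro-oxa-Michael reaction. The new axis is not a stereo element.

Key step: step 3

Assumption: (2S)-naringenin is taken as purchasable in enantiopure form, and the biaryl axis, which bears only three small ortho substituents, is taken as freely rotating, in line with a target structure that defines no axial configuration.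

**Step 1**
Reactants: 1 (2S)-naringenin
Product: 2 (2S)-sakuranetin
Conditions: MeOH (1.05 equiv), PPh3, DIAD, THF, 0 °C to rt
Reagents that add atoms: methanol (SMILES: CO)
Why: Mitsunobu etherification: the 7-OH, para to the C4 carbonyl, is by far the most acidic phenol of 1 and should be the one deprotonated by the PPh3/DIAD betaine and methylated by the methoxyphosphonium ion, while the chelated 5-OH and the less acidic 4'-OH stay free and the near-neutral medium leaves C2 untouched.

**Step 2**
Reactants: 2 (2S)-sakuranetin
Product: 3 (2S)-sakuranetin 4'-O-acetate
Conditions: Ac2O (1.1 equiv), pyridine, CH2Cl2, 0 °C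
Reagents that add atoms: acetic anhydride (SMILES: CC(=O)OC(C)=O)
Why: Chemoselective O-acylation of a phenol: with the 5-OH tied up in the hydrogen bond to the C4 carbonyl, the 4'-OH is the only reactive hydroxyl of 2, and pyridine at 0 °C is too weak a base to open the pyranone ring, so C2 should keep its (S) configuration.

**Step 3**
Reactants: 1 (2S)-naringenin; 3 (2S)-sakuranetin 4'-O-acetate
Product: 5 (2S,2''S)-4'''-O-acetyl derivative of the target, via ring B dienone tautomer 4 (not isolated)
Conditions: cytochrome P450 phenol-coupling enzyme (biflavonoid synthase of the plant CYP90J type, variant evolved for this pair) with cytochrome P450 reductase (yeast microsomes), NADP+ (cat.), D-glucose, glucose dehydrogenase, air, potassium phosphate buffer pH 7.0, 5% DMSO, 28 °C; 3 in excess (3 equiv), 1 fed slowly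
Reagents that add atoms: none
Why: Proposed new method: the oxoiron porphyrin radical cation of the P450 (tetravalent iron) abstracts the hydrogen atom of the 4'-OH of 1, and the phenoxyl radical, with spin density at C3', adds to C8 of 3; one-electron oxidation of the resulting cyclohexadienyl radical by the hydroxoiron species (tetravalent iron) with loss of the C8 proton gives dienone 4, which tautomerises to phenol 5, so that overall 1 + 3 + O2 + NADPH + H+ give 5 + 2 H2O + NADP+. The closest known reaction type is the P450-catalysed oxidative phenol coupling that joins two molecules of the flavone apigenin at C3' and C8'' in gymnosperm biflavonoid biosynthesis, alongside evolved P450 enzymes that cross-couple two different phenols; new here are flavanone substrates and a cross-coupling of two flavonoids. No ring is closed and no stereocentre is formed, since the two C2 centres lie far from the reacting carbons and stay untouched at pH 7 and the new axis bears only three small ortho substituents. The step needs cross-coupling over homo-coupling, and the design secures it from both sides: 3 has no oxidisable free phenol outside the chelate and so cannot become the radical partner, which allows its use in excess with recovery, while slow feeding keeps 1 dilute so that its radical meets ring A of 3 far more often than ring A of another molecule of 1. It also needs C8 over C6 and C–C over C–O bond formation; both carbons are electronically activated, so this choice rests on the binding pocket that imposes the 3',8'' linkage in the natural reaction. Oxygen rebound (hydroxylation at C3') and oxidative loss of the 7-O-methyl group must stay slower than radical coupling, which is the criterion by which variants are to be selected.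

**Step 4**
Reactants: 5 (2S,2''S)-4'''-O-acetyl derivative of the target
Product: 6 target
Conditions: HCl (1.25 M in MeOH), 0 °C to rt
Reagents that add atoms: none
Why: Acid-catalysed transesterification (methanolysis) of an aryl acetate should free the 4'''-OH without any base, so that neither pyranone ring can open to a chalcone by retro-oxa-Michael reaction and both (S) centres are kept.

**Compound list**

1 | (2S)-naringenin, (2S)-5,7-dihydroxy-2-(4-hydroxyphenyl)chroman-4-one | Oc1ccc(cc1)[C@@H]1CC(=O)c2c(O)cc(O)cc2O1 | starting material
2 | (2S)-sakuranetin, (2S)-5-hydroxy-2-(4-hydroxyphenyl)-7-methoxychroman-4-one | COc1cc(O)c2c(c1)O[C@H](c1ccc(O)cc1)CC2=O | intermediate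
3 | (2S)-sakuranetin 4'-O-acetate, 4-[(2S)-5-hydroxy-7-methoxy-4-oxochroman-2-yl]phenyl acetate | COc1cc(O)c2c(c1)O[C@H](c1ccc(OC(C)=O)cc1)CC2=O | intermediate
4 | ring B dienone tautomer of 5: C3'–C8'' coupled cyclohexa-2,4-dienone (C4'=O, C3' sp3 with H, configuration at C3' undefined) | O=C1C=CC([C@@H]2CC(=O)c3c(O)cc(O)cc3O2)=CC1c1c(OC)cc(O)c2c1O[C@H](c1ccc(OC(C)=O)cc1)CC2=O | intermediate
5 | (2S,2''S)-4'''-O-acetyl derivative of the target | COc1cc(O)c2c(c1-c1cc([C@@H]3CC(=O)c4c(O)cc(O)cc4O3)ccc1O)O[C@H](c1ccc(OC(C)=O)cc1)CC2=O | intermediate
6 | (2S)-8-[5-[(2S)-5,7-dihydroxy-4-oxochroman-2-yl]-2-hydroxyphenyl]-5-hydroxy-2-(4-hydroxyphenyl)-7-methoxychroman-4-one | COc1cc(O)c2c(c1-c1cc([C@@H]3CC(=O)c4c(O)cc(O)cc4O3)ccc1O)O[C@H](c1ccc(O)cc1)CC2=O | target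

**Count**

Total step count: 4. Longest linear sequence: 4 steps (1 → 2 → 3 → 5 → 6); naringenin 1 enters twice (steps 1 and 3).

**Steps most likely to fail**

1. Step 3 (Proposed new method). What may go wrong:
   - no turnover, because the enzyme family is known for the planar flavone and not for flavanones;
   - homo-coupling of 1 through its own ring A outrunning the cross-coupling;
   - bond formation at C6 or through oxygen;
   - oxygen rebound or oxidative O-demethylation;
   - premature loss of the acetate to esterases in the microsomal preparation.

   Fallback (known chemistry, a Suzuki–Miyaura coupling in place of the oxidative coupling), setting out from 3 and 1 and returning to the route at 6: 3 is acetylated at the chelated 5-OH (Ac2O, DMAP, pyridine) to (2S)-sakuranetin 5,4'-di-O-acetate F1. Electrophilic iodination (NIS, CF3CO2H as catalyst, MeCN) should then enter C8, the site favoured in 5-O-capped 5,7-dioxygenated flavonoids, to give (2S)-8-iodosakuranetin 5,4'-di-O-acetate F2. In parallel 1 is peracetylated to (2S)-naringenin 5,7,4'-tri-O-acetate F3. Sterically governed C–H borylation ([Ir(OMe)(cod)]2, 4,4'-di-tert-butyl-2,2'-bipyridine, B2pin2, THF, 60 °C) should place boron at C3' to give the 3'-pinacolboronate of naringenin triacetate F4: the two C–H bonds of ring A are each flanked by two substituents, and on ring B the position next to the small acetoxy group is more open than the one next to the branched C2. Suzuki–Miyaura coupling of F2 with F4 (Pd(OAc)2, SPhos, anhydrous K3PO4, toluene, 60 °C) would give the penta-O-acetate of the target F5. The methanolysis of step 4 would then remove all five acetates and deliver 6.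

2. Step 1. What may go wrong: incomplete discrimination between the 7-OH and the 4'-OH, leading to double alkylation, and difficult removal of the phosphine oxide from a polar phenol. Fallback (biocatalytic methyl transfer in place of chemical alkylation), setting out from 1 and returning at 2: an S-adenosylmethionine-dependent naringenin 7-O-methyltransferase, expressed in Escherichia coli whole cells that regenerate the cofactor, should methylate only the 7-OH at neutral pH; no new compound arises on the way (F0).

3. Step 4. What may go wrong: acid-promoted ionisation of the benzylic C2–O1 bond next to a 4-hydroxyphenyl ring, which would erode the configuration at C2 or C2'', or incomplete cleavage of the ester. Fallback (a different mask, removed with fluoride in place of acid), setting out from 2 and returning at 6: 2 is silylated (TBSCl, imidazole, DMF, 0 °C) to (2S)-sakuranetin 4'-O-tert-butyldimethylsilyl ether F6. This takes the place of 3 in the coupling of step 3 to give the 4'''-O-tert-butyldimethylsilyl ether of the target F7, and Et3N·3HF in THF at 0 °C should then free 6 under buffered, non-basic conditions.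

**Further compounds**

F1 | step 3 | (2S)-sakuranetin 5,4'-di-O-acetate | COc1cc(OC(C)=O)c2c(c1)O[C@H](c1ccc(OC(C)=O)cc1)CC2=O
F2 | step 3 | (2S)-8-iodosakuranetin 5,4'-di-O-acetate | COc1cc(OC(C)=O)c2c(c1I)O[C@H](c1ccc(OC(C)=O)cc1)CC2=O
F3 | step 3 | (2S)-naringenin 5,7,4'-tri-O-acetate | CC(=O)Oc1ccc(cc1)[C@@H]1CC(=O)c2c(OC(C)=O)cc(OC(C)=O)cc2O1
F4 | step 3 | 3'-pinacolboronate of (2S)-naringenin 5,7,4'-tri-O-acetate | CC(=O)Oc1ccc(cc1B1OC(C)(C)C(C)(C)O1)[C@@H]1CC(=O)c2c(OC(C)=O)cc(OC(C)=O)cc2O1
F5 | step 3 | penta-O-acetate of the target (5,7,4',5'',4'''-penta-O-acetyl) | COc1cc(OC(C)=O)c2c(c1-c1cc([C@@H]3CC(=O)c4c(OC(C)=O)cc(OC(C)=O)cc4O3)ccc1OC(C)=O)O[C@H](c1ccc(OC(C)=O)cc1)CC2=O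
F0 | step 1 | none | none
F6 | step 4 | (2S)-sakuranetin 4'-O-tert-butyldimethylsilyl ether | COc1cc(O)c2c(c1)O[C@H](c1ccc(O[Si](C)(C)C(C)(C)C)cc1)CC2=O
F7 | step 4 | 4'''-O-tert-butyldimethylsilyl ether of the target | COc1cc(O)c2c(c1-c1cc([C@@H]3CC(=O)c4c(O)cc(O)cc4O3)ccc1O)O[C@H](c1ccc(O[Si](C)(C)C(C)(C)C)cc1)CC2=O
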